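**Strategy**

Ring B is cut across C9–C10 and C7–C8. The route exploits the way ring B holds the quaternary C10 next to the tetrasubstituted C8=C9 alkene, with the oxygenated C7 on the other flank. That pattern is what a diene C10=C5–C6=C7 on ring A leaves when it adds to an alkyne C8≡C9. One enantioselective Diels–Alder reaction joins a 7-silyloxy diene from β-homocyclocitral with a nerol-derived alkynoyl oxazolidinone that already carries the complete (Z)-side chain. It closes ring B, forms both bonds, places the C8=C9 alkene and sets C10 and C7. The remaining C5=C6 alkene is then converted into the 5α-H/6β-acetoxy array under control of the 7α-oxygen.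

Key step: step 8

**Remarks before the route**

- Numbering: labdane numbering is used throughout (C1–C10 decalin; C11–C15 side chain; C16 the methyl on C13; C17 the carbon on C8; C20 the methyl on C10). β means the face of the C10 methyl and α the opposite face.
- Structure check: the diene geometry (O7 outside, C10 methyl inside) does give 7α-O trans to 10β-CH3, and the C7 silyloxy group does direct C7 to the acyl-bearing C8. No change of connectivity was needed.
- Design choices: the bulkier tert-butyldimethylsilyl group stays on O7 for the cycloaddition, and tert-butyldiphenylsilyl is used on O15 so that O7 can be unmasked beside it. The acyl group is kept on C8 until C5=C6 has been oxidised, because it switches off C8=C9.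
- Assumption: the copper chelate of the alkynoyl imide is taken to select its face as the chelates of alkenoyl imides do; if the sense proves opposite, the (R,R)-ligand is used and nothing else changes.

**Route**

Step 1
Reactants: 1 β-homocyclocitral [2-(2,6,6-trimethylcyclohex-1-en-1-yl)acetaldehyde]
Product: 2 (E)-tert-butyldimethyl{[2-(2,6,6-trimethylcyclohex-1-en-1-yl)ethenyl]oxy}silane (7-silyloxy diene C10=C5–C6=C7)
Conditions: TBSOTf, Et3N, CH2Cl2, 0 °C to rt
Reagents that add atoms: tert-butyldimethylsilyl triflate, CC(C)(C)[Si](C)(C)OS(=O)(=O)C(F)(F)F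
Why: Soft enolisation and O-silylation of the aldehyde (silyl enol ether formation) removes the doubly activated α-hydrogen to give the conjugated dienol ether, and the bulky trimethylcyclohexenyl group should turn away from the silyloxy group to give mainly the (E)-isomer, any (Z)-isomer being unable to reach the s-cis form needed in step 8.

Step 2
Reactants: 3 nerol [(2Z)-3,7-dimethylocta-2,6-dien-1-ol]
Product: 4 neryl tert-butyldiphenylsilyl ether
Conditions: TBDPSCl, imidazole, DMF, 0 °C to rt
Reagents that add atoms: tert-butylchlorodiphenylsilane, CC(C)(C)[Si](Cl)(c1ccccc1)c1ccccc1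
Why: Imidazole-promoted silylation of a primary alcohol is routine, and this robust silyl ether survives the later selective unmasking of O7.

Step 3
Reactants: 4 neryl tert-butyldiphenylsilyl ether
Product: 5 6,7-epoxyneryl tert-butyldiphenylsilyl ether (racemic at the epoxide carbon)
Conditions: mCPBA, CH2Cl2, −20 to 0 °C
Reagents that add atoms: 3-chloroperbenzoic acid, OOC(=O)c1cccc(Cl)c1
Why: Prilezhaev epoxidation should take the remote, electron-rich trisubstituted alkene first, because the 2,3-alkene is deactivated inductively and shielded by the allylic silyloxy group; the new stereocentre is destroyed in step 4.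

Step 4
Reactants: 5 6,7-epoxyneryl tert-butyldiphenylsilyl ether
Product: 6 (4Z)-6-(tert-butyldiphenylsilyloxy)-4-methylhex-4-enal
Conditions: H5IO6, THF/Et2O, 0 °C
Reagents that add atoms: none
Why: Periodic acid opens the epoxide and cleaves the resulting glycol in one operation (Malaprade-type cleavage), releasing acetone and leaving the (Z)-alkene untouched, the aldehyde oxygen being the former epoxide oxygen.

Step 5
Reactants: 6 (4Z)-6-(tert-butyldiphenylsilyloxy)-4-methylhex-4-enal
Product: 7 tert-butyl{[(2Z)-3-methylhept-2-en-6-yn-1-yl]oxy}diphenylsilane (terminal alkyne)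
Conditions: dimethyl (1-diazo-2-oxopropyl)phosphonate, K2CO3, MeOH, 0 °C to rt
Reagents that add atoms: dimethyl (1-diazo-2-oxopropyl)phosphonate, COP(=O)(OC)C(=[N+]=[N-])C(C)=O
Why: Seyferth–Gilbert homologation with the Ohira–Bestmann reagent converts the aldehyde into the terminal alkyne under mild carbonate conditions that leave the silyl ether and the (Z)-alkene unchanged.

Step 6
Reactants: 7 tert-butyl{[(2Z)-3-methylhept-2-en-6-yn-1-yl]oxy}diphenylsilane
Product: 9 (6Z)-8-(tert-butyldiphenylsilyloxy)-6-methyloct-6-en-2-ynoic acid, via lithium acetylide 8 (not isolated)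
Conditions: n-BuLi, THF, −78 °C; then CO2 (gas), −78 to 0 °C; cold 1 M HCl work-up
Reagents that add atoms: carbon dioxide, O=C=O; n-butyllithium, [Li]CCCC (lithium only, in 8)
Why: Deprotonation of the terminal alkyne and carboxylation of the lithium acetylide with CO2 is the standard route to 2-alkynoic acids.

Step 7
Reactants: 9 (6Z)-8-(tert-butyldiphenylsilyloxy)-6-methyloct-6-en-2-ynoic acid; 10 oxazolidin-2-one
Product: 12 3-[(6Z)-8-(tert-butyldiphenylsilyloxy)-6-methyloct-6-en-2-ynoyl]oxazolidin-2-one (alkyne carbons C8 and C9), via mixed pivalic anhydride 11 (not isolated)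
Conditions: PivCl, Et3N, THF, −20 °C; then oxazolidin-2-one, LiCl, −20 °C to rt
Reagents that add atoms: pivaloyl chloride, CC(C)(C)C(Cl)=O (pivaloyl group only in 11)
Why: Mixed-anhydride N-acylation of the oxazolidinone (pivaloyl activation, LiCl-assisted) is the established way to N-acyl oxazolidinones and avoids an acid chloride that could add HCl across the ynoate.

Step 8
Reactants: 2 (E)-7-silyloxy diene; 12 alkynoyl oxazolidinone
Product: 13 3-[7α-(tert-butyldimethylsilyloxy)-15-(tert-butyldiphenylsilyloxy)labda-5,8,13(Z)-trien-17-oyl]oxazolidin-2-one (ring B cyclohexa-1,4-diene, 10β-methyl)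
Conditions: [Cu((S,S)-t-Bu-box)](SbF6)2 (10 mol %; t-Bu-box = 2,2-bis[(4S)-4-tert-butyl-4,5-dihydro-1,3-oxazol-2-yl]propane), 2 (2 equiv), CH2Cl2, −20 °C to rt
Reagents that add atoms: none
Why: Proposed new method: two-point binding of the imide carbonyls of 12 to the cationic divalent copper centre lowers the LUMO of the alkyne π-bond conjugated with the acyl group, and diene 2 adds in an asynchronous normal-demand [4+2] cycloaddition in which the electron-rich terminus C10 bonds to the β-carbon C9 ahead of C7–C8, the closest known reaction types being the thermal Diels–Alder additions of 1,3,3-trimethyl-2-vinylcyclohexene to acetylenic esters and the Diels–Alder reactions of alkenoyl oxazolidinones catalysed by divalent copper bis(oxazoline) complexes. Ring B closes as a six-membered carbocycle by suprafacial union of both diene termini with the two alkyne carbons (at the stepwise limit a 6-exo-trig aldol-type closure of C8 onto the C7 oxocarbenium ion), and the alkyne leaves the C8=C9 double bond in place. The regiochemistry needed, C7 to the acyl-bearing C8, is secured by the silyloxy group on C7, which puts the largest HOMO coefficient on C10. The relation between the two new stereocentres is fixed by the diene alone, since the ring holds the C10 methyl inside and the (E)-enol ether holds O7 outside, so that they end up trans (7α-O, 10β-CH3) on either face. The absolute sense is set by the ligand: the tert-butyl group beside the bound acyl oxygen closes one face of the planar chelate, and the diene should add to the open face with its C5–C6 unit over the copper-bound acyl oxygen and away from the N–CH2 group of the oxazolidinone, which leads to 13. The step also needs ring closure to outrun silyl transfer (a Mukaiyama–Michael outcome), which the bulky tert-butyldimethylsilyl group and the non-coordinating SbF6 counter-ion are chosen to favour.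

Step 9
Reactants: 13 Diels–Alder adduct
Product: 14 3-[15-(tert-butyldiphenylsilyloxy)-7α-hydroxylabda-5,8,13(Z)-trien-17-oyl]oxazolidin-2-one
Conditions: HF·pyridine, pyridine, THF, 0 °C to rt
Reagents that add atoms: none
Why: Selective desilylation with buffered acidic fluoride should remove the secondary tert-butyldimethylsilyl ether while the primary tert-butyldiphenylsilyl ether, far more stable to this reagent, stays.

Step 10
Reactants: 14 7α-hydroxy triene
Product: 15 3-[15-(tert-butyldiphenylsilyloxy)-5α,6α-epoxy-7α-hydroxylabda-8,13(Z)-dien-17-oyl]oxazolidin-2-one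
Conditions: VO(acac)2 (5 mol %), t-BuOOH, CH2Cl2, 0 °C to rt
Reagents that add atoms: tert-butyl hydroperoxide, CC(C)(C)OO
Why: In this hydroxyl-directed vanadium-catalysed epoxidation the pseudoaxial 7α-hydroxyl delivers the oxidant to the α-face of the allylic C5=C6 bond, while C8=C9 is switched off by conjugation with the imide and C13=C14 has no free allylic hydroxyl.

Step 11
Reactants: 15 epoxy alcohol
Product: 16 3-[15-(tert-butyldiphenylsilyloxy)-5α,6α-epoxy-7α-(triethylsilyloxy)labda-8,13(Z)-dien-17-oyl]oxazolidin-2-one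
Conditions: Et3SiCl, imidazole, DMAP (cat.), DMF, 0 °C to rt
Reagents that add atoms: chlorotriethylsilane, CC[Si](Cl)(CC)CC
Why: Routine silylation re-masks O7 with a small triethylsilyl group, so that after the next step only C6 carries a free hydroxyl.

Step 12
Reactants: 16 silylated epoxide
Product: 17 3-[15-(tert-butyldiphenylsilyloxy)-6α-hydroxy-7α-(triethylsilyloxy)labda-8,13(Z)-dien-17-oyl]oxazolidin-2-one (5α-H, trans ring fusion)
Conditions: Cp2TiCl2, Mn, THF, rt; then 16, 1,4-cyclohexadiene, rt
Reagents that add atoms: none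
Why: In this reductive epoxide opening (Nugent–RajanBabu reagent) Cp2TiCl, in which titanium is trivalent, cleaves the C5–O bond to the tertiary C5 radical, which should take a hydrogen atom from 1,4-cyclohexadiene on the α-face because the β-face is closed by the axial methyl groups on C4 and C10, giving the trans ring fusion and the 6α-alcohol.

Step 13
Reactants: 17 6α-alcohol
Product: 18 3-[15-(tert-butyldiphenylsilyloxy)-6-oxo-7α-(triethylsilyloxy)labda-8,13(Z)-dien-17-oyl]oxazolidin-2-one (5α-H)
Conditions: Dess–Martin periodinane, CH2Cl2, 0 °C to rt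
Reagents that add atoms: none
Why: Dess–Martin oxidation turns the hindered secondary alcohol into the ketone under near-neutral conditions that should not epimerise C5 or C7.

Step 14
Reactants: 18 6-ketone
Product: 19 15-(tert-butyldiphenylsilyloxy)-7α-(triethylsilyloxy)labda-8,13(Z)-diene-6β,17-diol
Conditions: LiBH4, MeOH, THF, 0 °C to rt
Reagents that add atoms: none
Why: In this hydride reduction the ketone should be attacked from the α-face, because the β-face is blocked by the syn-axial methyl groups on C4 and C10, giving the axial 6β-alcohol, and the same reagent cleaves the N-acyl oxazolidinone reductively to the primary allylic alcohol.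

Step 15
Reactants: 19 6β,17-diol
Product: 21 15-(tert-butyldiphenylsilyloxy)-7α-(triethylsilyloxy)labda-8,13(Z)-dien-6β-ol (C17 now methyl), via allylic mesylate 20 (not isolated)
Conditions: Ms2O, Et3N, THF, −40 °C; then LiEt3BH, −40 to 0 °C
Reagents that add atoms: methanesulfonic anhydride, CS(=O)(=O)OS(C)(=O)=O (mesyl group only in 20)
Why: Selective sulfonylation of the primary allylic hydroxyl (the 6β-hydroxyl is too hindered) followed by SN2 displacement of the mesylate by hydride turns C17 into the methyl group, attack at the fully substituted C9 with allylic shift being blocked sterically.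

Step 16
Reactants: 21 6β-alcohol
Product: 23 6β-acetoxy-15-(tert-butyldiphenylsilyloxy)-7α-(triethylsilyloxy)labda-8,13(Z)-diene, via potassium alkoxide 22 (not isolated)
Conditions: KN(SiMe3)2, THF, −78 °C; then Ac2O, −78 to 0 °C
Reagents that add atoms: acetic anhydride, CC(=O)OC(C)=O; potassium bis(trimethylsilyl)amide, C[Si](C)(C)N([K])[Si](C)(C)C (potassium only, in 22)
Why: O-Acylation of a preformed alkoxide should acetylate the 6β-hydroxyl despite its two syn-axial methyl neighbours, and the anti arrangement of O6 and O7 rules out silyl migration.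

Step 17
Reactants: 23 acetate bis-silyl ether
Product: 24 6β-acetoxylabda-8,13(Z)-diene-7α,15-diol (CNP0183298.2)
Conditions: Bu4NF, AcOH, THF, rt
Reagents that add atoms: none
Why: Fluoride-mediated desilylation buffered with acetic acid frees O7 and O15 together, and the hindered 6β-acetate cannot migrate to the trans-diaxial 7α-hydroxyl.

**Compound list**

1 | β-homocyclocitral, 2-(2,6,6-trimethylcyclohex-1-en-1-yl)acetaldehyde | CC1=C(CC=O)C(C)(C)CCC1 | starting material
2 | (E)-tert-butyldimethyl{[2-(2,6,6-trimethylcyclohex-1-en-1-yl)ethenyl]oxy}silane | CC1=C(/C=C/O[Si](C)(C)C(C)(C)C)C(C)(C)CCC1 | intermediate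
3 | nerol, (2Z)-3,7-dimethylocta-2,6-dien-1-ol | CC(C)=CCC/C(C)=C\CO | starting material
4 | neryl tert-butyldiphenylsilyl ether | CC(C)=CCC/C(C)=C\CO[Si](c1ccccc1)(c1ccccc1)C(C)(C)C | intermediate
5 | 6,7-epoxyneryl tert-butyldiphenylsilyl ether (racemic epoxide) | CC1(C)OC1CC/C(C)=C\CO[Si](c1ccccc1)(c1ccccc1)C(C)(C)C | intermediate
6 | (4Z)-6-(tert-butyldiphenylsilyloxy)-4-methylhex-4-enal | O=CCC/C(C)=C\CO[Si](c1ccccc1)(c1ccccc1)C(C)(C)C | intermediate
7 | tert-butyl{[(2Z)-3-methylhept-2-en-6-yn-1-yl]oxy}diphenylsilane | C#CCC/C(C)=C\CO[Si](c1ccccc1)(c1ccccc1)C(C)(C)C | intermediate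
8 | lithium acetylide of 7 (formed in the flask) | [Li]C#CCC/C(C)=C\CO[Si](c1ccccc1)(c1ccccc1)C(C)(C)C | intermediate
9 | (6Z)-8-(tert-butyldiphenylsilyloxy)-6-methyloct-6-en-2-ynoic acid | OC(=O)C#CCC/C(C)=C\CO[Si](c1ccccc1)(c1ccccc1)C(C)(C)C | intermediate
10 | oxazolidin-2-one | O=C1NCCO1 | starting material
11 | mixed anhydride of 9 with pivalic acid (formed in the flask) | CC(C)(C)C(=O)OC(=O)C#CCC/C(C)=C\CO[Si](c1ccccc1)(c1ccccc1)C(C)(C)C | intermediate
12 | 3-[(6Z)-8-(tert-butyldiphenylsilyloxy)-6-methyloct-6-en-2-ynoyl]oxazolidin-2-one | O=C(C#CCC/C(C)=C\CO[Si](c1ccccc1)(c1ccccc1)C(C)(C)C)N1CCOC1=O | intermediate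
13 | 3-[7α-(tert-butyldimethylsilyloxy)-15-(tert-butyldiphenylsilyloxy)labda-5,8,13(Z)-trien-17-oyl]oxazolidin-2-one | C1=C2C(C)(C)CCC[C@]2(C)C(CC/C(C)=C\CO[Si](c3ccccc3)(c3ccccc3)C(C)(C)C)=C(C(=O)N3CCOC3=O)[C@@H]1O[Si](C)(C)C(C)(C)C | intermediate
14 | 3-[15-(tert-butyldiphenylsilyloxy)-7α-hydroxylabda-5,8,13(Z)-trien-17-oyl]oxazolidin-2-one | C1=C2C(C)(C)CCC[C@]2(C)C(CC/C(C)=C\CO[Si](c3ccccc3)(c3ccccc3)C(C)(C)C)=C(C(=O)N3CCOC3=O)[C@@H]1O | intermediate
15 | 3-[15-(tert-butyldiphenylsilyloxy)-5α,6α-epoxy-7α-hydroxylabda-8,13(Z)-dien-17-oyl]oxazolidin-2-one | O[C@H]1C(C(=O)N2CCOC2=O)=C(CC/C(C)=C\CO[Si](c2ccccc2)(c2ccccc2)C(C)(C)C)[C@@]3(C)CCCC(C)(C)[C@@]34O[C@@H]14 | intermediate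
16 | 3-[15-(tert-butyldiphenylsilyloxy)-5α,6α-epoxy-7α-(triethylsilyloxy)labda-8,13(Z)-dien-17-oyl]oxazolidin-2-one | CC[Si](CC)(CC)O[C@H]1C(C(=O)N2CCOC2=O)=C(CC/C(C)=C\CO[Si](c2ccccc2)(c2ccccc2)C(C)(C)C)[C@@]3(C)CCCC(C)(C)[C@@]34O[C@@H]14 | intermediate
17 | 3-[15-(tert-butyldiphenylsilyloxy)-6α-hydroxy-7α-(triethylsilyloxy)labda-8,13(Z)-dien-17-oyl]oxazolidin-2-one (5α-H) | O[C@H]1[C@@H](O[Si](CC)(CC)CC)C(C(=O)N2CCOC2=O)=C(CC/C(C)=C\CO[Si](c2ccccc2)(c2ccccc2)C(C)(C)C)[C@@]3(C)CCCC(C)(C)[C@H]13 | intermediate
18 | 3-[15-(tert-butyldiphenylsilyloxy)-6-oxo-7α-(triethylsilyloxy)labda-8,13(Z)-dien-17-oyl]oxazolidin-2-one (5α-H) | O=C1[C@@H](O[Si](CC)(CC)CC)C(C(=O)N2CCOC2=O)=C(CC/C(C)=C\CO[Si](c2ccccc2)(c2ccccc2)C(C)(C)C)[C@@]3(C)CCCC(C)(C)[C@H]13 | intermediate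
19 | 15-(tert-butyldiphenylsilyloxy)-7α-(triethylsilyloxy)labda-8,13(Z)-diene-6β,17-diol | O[C@@H]1[C@@H](O[Si](CC)(CC)CC)C(CO)=C(CC/C(C)=C\CO[Si](c2ccccc2)(c2ccccc2)C(C)(C)C)[C@@]3(C)CCCC(C)(C)[C@H]13 | intermediate
20 | 17-methanesulfonate of 19 (formed in the flask) | O[C@@H]1[C@@H](O[Si](CC)(CC)CC)C(COS(C)(=O)=O)=C(CC/C(C)=C\CO[Si](c2ccccc2)(c2ccccc2)C(C)(C)C)[C@@]3(C)CCCC(C)(C)[C@H]13 | intermediate
21 | 15-(tert-butyldiphenylsilyloxy)-7α-(triethylsilyloxy)labda-8,13(Z)-dien-6β-ol | O[C@@H]1[C@@H](O[Si](CC)(CC)CC)C(C)=C(CC/C(C)=C\CO[Si](c2ccccc2)(c2ccccc2)C(C)(C)C)[C@@]3(C)CCCC(C)(C)[C@H]13 | intermediate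
22 | potassium 6β-alkoxide of 21 (formed in the flask) | [K]O[C@@H]1[C@@H](O[Si](CC)(CC)CC)C(C)=C(CC/C(C)=C\CO[Si](c2ccccc2)(c2ccccc2)C(C)(C)C)[C@@]3(C)CCCC(C)(C)[C@H]13 | intermediate
23 | 6β-acetoxy-15-(tert-butyldiphenylsilyloxy)-7α-(triethylsilyloxy)labda-8,13(Z)-diene | CC(=O)O[C@@H]1[C@@H](O[Si](CC)(CC)CC)C(C)=C(CC/C(C)=C\CO[Si](c2ccccc2)(c2ccccc2)C(C)(C)C)[C@@]3(C)CCCC(C)(C)[C@H]13 | intermediate
24 | 6β-acetoxylabda-8,13(Z)-diene-7α,15-diol (CNP0183298.2) | CC(=O)O[C@@H]1[C@@H](O)C(C)=C(CC/C(C)=C\CO)[C@@]2(C)CCCC(C)(C)[C@H]12 | target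

**Step count**

Total: 17 steps. Longest linear sequence: 16 steps (steps 2 to 17, nerol to 24).

**Steps most likely to fail**

1. Step 8 (proposed new method). What may go wrong: the congested C9–C10 bond may form too slowly; the silyl group may transfer after the first bond, ending in a conjugate-addition product and no ring closure; or the catalyst may select the alkyne face weakly or in the opposite sense. Fallback with known chemistry: set out from 2 and 12 and heat them without catalyst (toluene, sealed tube, 130–150 °C, or 10–12 kbar in CH2Cl2). This is the thermal Diels–Alder mode established for 1,3,3-trimethyl-2-vinylcyclohexene with acetylenic carbonyl dienophiles. The relative configuration is still fixed by the diene, so the product is 13 together with the enantiomeric adduct F1. Preparative chromatography on a chiral stationary phase removes F1 and the route is rejoined at 13.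

2. Step 12. What may go wrong: hydrogen-atom delivery to the C5 radical may occur in part from the β-face and give the cis ring fusion, or the trivalent titanium reagent may reduce the conjugated imide. Fallback, setting out from 16: the opening is run as before and the alcohols are not separated, so that 17 is carried on together with the cis-fused 5β-epimer F2. Dess–Martin oxidation converts the mixture into 18 and the 5β-ketone F3. Because C5 is now α to the ketone, F3 is equilibrated with DBU in toluene at rt to the trans-fused isomer, which should be the more stable ring fusion for decalones of this type. C7 should hold, since a 7β-silyloxy group would eclipse the acyl substituent on C8. The C5 configuration is then set by thermodynamic control and no longer by the face of hydrogen transfer, and the route is rejoined at 18.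

3. Step 14. What may go wrong: hydride may attack the ring carbonyl of the hindered imide and open the oxazolidinone, and face selection at C6 may be incomplete because the α-face carries the axial 7-silyloxy group. Fallback, setting out from 18: the two reductions are separated. NaBH4 (MeOH/THF, −20 °C) reduces only the ketone and gives the 6β-hydroxy imide F4. LiOH/H2O2 (THF/H2O, 0 °C) then cleaves the imide at the exocyclic carbonyl, as hydroperoxide does even with hindered imides, and gives the 6β-hydroxy acid F5. LiAlH4 (THF, 0 °C) reduces the acid to the diol, and the route is rejoined at 19.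

**Further compounds**

F1 | step 8 | enantiomer of adduct 13 | C1=C2C(C)(C)CCC[C@@]2(C)C(CC/C(C)=C\CO[Si](c3ccccc3)(c3ccccc3)C(C)(C)C)=C(C(=O)N3CCOC3=O)[C@H]1O[Si](C)(C)C(C)(C)C
F2 | step 12 | 5β-epimer of 17 (cis ring fusion) | O[C@H]1[C@@H](O[Si](CC)(CC)CC)C(C(=O)N2CCOC2=O)=C(CC/C(C)=C\CO[Si](c2ccccc2)(c2ccccc2)C(C)(C)C)[C@@]3(C)CCCC(C)(C)[C@@H]13
F3 | step 12 | 5β-epimer of ketone 18 (cis ring fusion) | O=C1[C@@H](O[Si](CC)(CC)CC)C(C(=O)N2CCOC2=O)=C(CC/C(C)=C\CO[Si](c2ccccc2)(c2ccccc2)C(C)(C)C)[C@@]3(C)CCCC(C)(C)[C@@H]13
F4 | step 14 | 3-[15-(tert-butyldiphenylsilyloxy)-6β-hydroxy-7α-(triethylsilyloxy)labda-8,13(Z)-dien-17-oyl]oxazolidin-2-one | O[C@@H]1[C@@H](O[Si](CC)(CC)CC)C(C(=O)N2CCOC2=O)=C(CC/C(C)=C\CO[Si](c2ccccc2)(c2ccccc2)C(C)(C)C)[C@@]3(C)CCCC(C)(C)[C@H]13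
F5 | step 14 | 15-(tert-butyldiphenylsilyloxy)-6β-hydroxy-7α-(triethylsilyloxy)labda-8,13(Z)-dien-17-oic acid | O[C@@H]1[C@@H](O[Si](CC)(CC)CC)C(C(O)=O)=C(CC/C(C)=C\CO[Si](c2ccccc2)(c2ccccc2)C(C)(C)C)[C@@]3(C)CCCC(C)(C)[C@H]13
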